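**Kanzonol S by de novo construction of ring A on an enantioenriched dihydropyranone**

Target 17 is (2S)-8-[(E)-4-acetoxy-3-methylbut-2-enyl]-5,7,3',4'-tetrahydroxyflavanone. Flavanone numbering (O1, C2, C3, C4, C4a, C5–C8, C8a) is used for the corresponding atoms of every precursor. Ar = 3,4-bis(tert-butyldimethylsilyloxy)phenyl, TBS = tert-butyldimethylsilyl, TMS = trimethylsilyl.

## The problem

Kanzonol S (17) is a (2S)-flavanone. Ring A is a phloroglucinol (C5–OH, C7–OH, O1 on C8a), ring C a dihydropyranone with the only stereocentre (C2, benzylic, bearing catechol ring B), and C8 carries an (E)-4-acetoxy-3-methylbut-2-enyl chain. The hardest point is the position of that chain. C6 and C8 of a phloroglucinol are electronically alike, and in an open acylphloroglucinol the two ortho oxygens are alike too, so "C8 or C6" is decided only by which oxygen becomes O1. Any route that alkylates the arene, or closes ring C onto a finished ring A, must therefore win a regiochemical contest. C2 has no neighbouring stereocentre to control it and must be set by a reagent; once ring A is aromatic it is labile, because base opens ring C by retro-oxa-Michael reaction to the chalcone. The chain holds a trisubstituted (E)-alkene and a primary allylic acetate that must coexist with four free phenols at the end. This excludes hydrogenolysis, zerovalent palladium, strong base and nucleophiles late in the route, and makes a late selective acetylation unattractive. The catechol is prone to oxidation and is best kept silylated until the last step.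

The feature that the plan exploits is that ring A is a folded polyketide. The unit O1–C8a=C4a–C4=O is the vinylogous-ester double bond of a 2-aryl-2,3-dihydro-4H-pyran-4-one, which can exist without ring A. The remaining carbons C8–C7–C6–C5 have the oxidation pattern of an acetoacetyl ketene (C7 acyl carbon, C5 ketene carbon), which a 1,3-dioxin-4-one releases on heating without any reagent. Before ring A is closed, C8 is the only sp3 carbon flanked by two vinylogous carbonyl systems, so the chain can be attached there and nowhere else.

## Retrosynthesis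

17 ⇐ 16. Only the two aryl O–Si bonds are cut. Silyl ethers are the one catechol protection that can be removed (fluoride, slightly acidic) without touching the allylic acetate, the alkene or C2.

16 ⇐ 13 (through 14 and 15). The C4a–C5 bond is cut and ring A is unfolded to acylketene 14, stored as the dioxinone of 13. The neighbouring cut, C5–C6 (Dieckmann closure of a methyl ketone onto a C4a ester), would need a dianion, which would destroy the acetate and endanger C2 by elimination of O1. A cut at C8–C8a would need a leaving group on C8a. The C4a–C5 cut needs only heat. In 13, O1 is already bonded to C8a and the chain already sits on C8, so the forward reaction has no regiochemical choice to make; it only has to form a six-membered ring and tautomerise.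

13 ⇐ 9 + 12. The C8–C1'' bond is cut. In 9, C8 is a methylene between the enol-ether carbons of the pyranone and the dioxinone, the only doubly activated sp3 carbon, so one equivalent of base and an allylic halide suffice. The complete chain, with (E) geometry and acetate, arrives in chloride 12, so no oxidation or acetylation is needed on the polyphenol later.

9 ⇐ 8 ⇐ 5 + 7. The C8–C8a bond is cut. Pyranone 5 is electrophilic at C8a as its silyloxy-pyrylium ion, and the silyl dienol ether 7 of the diketene–acetone adduct is nucleophilic at its γ-carbon (the future C8). Conjugate addition gives enol ether 8 with the double bond fixed on the C4–C4a side, and dehydrogenation restores the vinylogous ester in 9. This replaces a C–H bond of 5 by the four-carbon unit C8–C5 in two standard operations.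

5 ⇐ 2 + 3, and 2 ⇐ 1. Ring C is cut at C2–C3 and O1–C8a (hetero-Diels–Alder retron). Catalytic asymmetric addition of Danishefsky's diene 3 to aldehyde 2 sets C2 by catalyst control before any phenol-type leaving group exists on O1, so C2 cannot racemise through a chalcone until the last two steps, which are neutral or weakly acidic.

12 ⇐ 11 ⇐ 10, and 7 ⇐ 6. The chain comes from isoprene monoxide 10 by SN2' opening with chloride to (E)-chloro alcohol 11, then acetylation. Dienol ether 7 comes from commercial dioxinone 6 by deprotonation and silylation.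

## Roads not taken

Alternative 1: the chalcone route, the most obvious one. The cut is O1–C2. Forward, C-prenylated acetophenone A1 is condensed with a protected 3,4-dihydroxybenzaldehyde to chalcone A2, which is closed by oxa-Michael addition to flavanone A3; allylic oxidation of the (E)-methyl group, acetylation and deprotection follow. This has to win three contests that the chosen plan avoids. The two ortho oxygens of A1 must be differentiated, or both 6- and 8-substituted flavanones form. The ring closure is reversible and base-mediated, so A3 is racemic unless an activating group is added for asymmetric catalysis and removed again. Oxidation and acetylation are carried out late on an electron-rich polyphenol, at the cost of three or four extra steps.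

Alternative 2: late C8 allylation of a finished flavanone by aromatic Claisen rearrangement. The cut is C8–C1''. Forward, the 7-OH of enantioenriched 3',4'-disilyl eriodictyol A4 is converted to tertiary allyl ether A5, and a [3,3] shift gives the chain. The shift can end at C6 as well as C8. The alkene geometry is set in a chair transition state between a methyl and an acetoxymethyl group of similar size, so an E/Z mixture is expected. A4 itself still needs an asymmetric flavanone synthesis and must be heated as a base-labile 5-hydroxyflavanone.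

Alternative 3: asymmetric conjugate arylation of a chromone. The cut is C2–C1'. Forward, arylboronic acid A7 is added catalytically and enantioselectively to 8-substituted chromone A6. C2 is set in one step, but A6 needs the same regiodefined 8-substituted ring A, made from a C-alkylated acetophenone, so the C6/C8 contest is only moved. 5,7-Dialkoxychromones are deactivated acceptors. The chain cannot carry its allylic acetate through a transition-metal-catalysed step that ionises allylic esters, so protecting-group exchange and acetylation return at the end.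

Key step: step 9

Assumption: the catalyst from (S)-BINOL and Ti(OiPr)4 is taken to deliver the diene to the Si face of aldehyde 2, as this catalyst family does with aryl aldehydes; Si-face attack is what (S) at C2 requires, and the mirror-image ligand is used if the sense proves opposite.

## Route

Step 1
Reactants: 1 3,4-dihydroxybenzaldehyde
Product: 2 3,4-bis(tert-butyldimethylsilyloxy)benzaldehyde
Conditions: TBSCl, imidazole, DMF, 23 °C
Reagents that add atoms: tert-butyldimethylsilyl chloride (TBSCl), CC(C)(C)[Si](C)(C)Cl
Why: Standard silylation of both phenols; the aryl silyl ethers tolerate the Lewis-acid, palladium and thermal steps that follow and are removed at the end without harming the acetate.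

Step 2
Reactants: 2 3,4-bis(tert-butyldimethylsilyloxy)benzaldehyde; 3 Danishefsky's diene, (E)-1-methoxy-3-(trimethylsilyloxy)buta-1,3-diene
Product: 5 (2S)-2-Ar-2,3-dihydro-4H-pyran-4-one, via Mukaiyama aldol adduct 4 (not isolated)
Conditions: (S)-BINOL (20 mol %), Ti(OiPr)4 (10 mol %), CF3CO2H (cat.), 4 Å MS, Et2O, −20 °C; then CF3CO2H, CH2Cl2, 0 °C
Reagents that add atoms: none
Why: Catalytic asymmetric hetero-Diels–Alder reaction in its Mukaiyama-aldol/cyclisation form; the chiral BINOL–titanium complex directs the diene to the Si face of the aldehyde, which sets C2 as (S), and acid closes 4 to the pyranone with loss of methanol and the silyl group.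

Step 3
Reactants: 6 2,2,6-trimethyl-4H-1,3-dioxin-4-one
Product: 7 2,2-dimethyl-6-methylidene-4-(trimethylsilyloxy)-6H-1,3-dioxine
Conditions: LiN(iPr)2, THF, −78 °C; TMSCl, −78 to 0 °C
Reagents that add atoms: chlorotrimethylsilane (TMSCl), C[Si](C)(C)Cl
Why: γ-Deprotonation of the vinylogous ester and O-silylation give the known silyl dienol ether, a γ-nucleophilic acetoacetate equivalent.

Step 4
Reactants: 5 (2S)-2-Ar-2,3-dihydro-4H-pyran-4-one; 7 2,2-dimethyl-6-methylidene-4-(trimethylsilyloxy)-6H-1,3-dioxine
Product: 8 (2S,6R)-2-Ar-6-[(2,2-dimethyl-4-oxo-4H-1,3-dioxin-6-yl)methyl]-4-(trimethylsilyloxy)-3,6-dihydro-2H-pyran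
Conditions: TMSOTf (10 mol %), CH2Cl2, −78 °C; Et3N quench; used crude
Reagents that add atoms: none
Why: Vinylogous Mukaiyama–Michael addition; silylation of the C4 carbonyl gives a silyloxy-pyrylium ion that the dienol ether attacks at C8a through its γ-carbon, anti to the aryl group (2,6-trans; this centre is erased in step 5). Silyl transfer regenerates the catalyst and fixes the enol ether on the C4–C4a side.

Step 5
Reactants: 8 (2S,6R)-2-Ar-6-[(2,2-dimethyl-4-oxo-4H-1,3-dioxin-6-yl)methyl]-4-(trimethylsilyloxy)-3,6-dihydro-2H-pyran
Product: 9 6-{[(2S)-2-Ar-4-oxo-3,4-dihydro-2H-pyran-6-yl]methyl}-2,2-dimethyl-4H-1,3-dioxin-4-one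
Conditions: Pd(OAc)2 (1.1 equiv), MeCN, 23 °C
Reagents that add atoms: none
Why: Saegusa–Ito oxidation; the regiodefined silyl enol ether gives a palladium enolate at C4a whose only β-hydrogen is on C8a, so elimination restores the C4a=C8a vinylogous ester, now substituted at C8a; C2 is not involved.

Step 6
Reactants: 10 2-methyl-2-vinyloxirane (isoprene monoxide, racemic)
Product: 11 (E)-4-chloro-2-methylbut-2-en-1-ol
Conditions: TiCl4, CH2Cl2, −85 °C; aqueous HCl work-up
Reagents that add atoms: titanium tetrachloride (TiCl4), Cl[Ti](Cl)(Cl)Cl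
Why: Known SN2' opening of the titanium-bound vinyl epoxide with delivery of chloride to the vinyl terminus; it gives the (E)-allylic chloro alcohol, and the geometry is never again exposed to a metal that could isomerise it.

Step 7
Reactants: 11 (E)-4-chloro-2-methylbut-2-en-1-ol
Product: 12 (E)-4-chloro-2-methylbut-2-en-1-yl acetate
Conditions: Ac2O, pyridine, DMAP (cat.), CH2Cl2, 0 °C
Reagents that add atoms: acetic anhydride, CC(=O)OC(C)=O
Why: Routine acetylation of the primary alcohol; the acetate of the target is installed here, before any phenol exists.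

Step 8
Reactants: 9 6-{[(2S)-2-Ar-4-oxo-3,4-dihydro-2H-pyran-6-yl]methyl}-2,2-dimethyl-4H-1,3-dioxin-4-one; 12 (E)-4-chloro-2-methylbut-2-en-1-yl acetate
Product: 13 (E)-5-[(2S)-2-Ar-4-oxo-3,4-dihydro-2H-pyran-6-yl]-5-(2,2-dimethyl-4-oxo-4H-1,3-dioxin-6-yl)-2-methylpent-2-en-1-yl acetate (both epimers at C8)
Conditions: NaH (1.05 equiv), THF, 0 °C; then 12, Bu4NI (10 mol %), 0 to 23 °C
Reagents that add atoms: none
Why: SN2 C-alkylation of the anion at C8, which is stabilised by both vinylogous carbonyl systems; dienolates bearing a β-oxygen alkylate at the γ-carbon, and C8 is γ to both. Direct displacement of the primary allylic chloride keeps the (E) geometry, and the new centre at C8 is of no consequence because it becomes aromatic.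

Step 9
Reactants: 13 (E)-5-[(2S)-2-Ar-4-oxo-3,4-dihydro-2H-pyran-6-yl]-5-(2,2-dimethyl-4-oxo-4H-1,3-dioxin-6-yl)-2-methylpent-2-en-1-yl acetate
Product: 16 3',4'-bis-O-TBS-kanzonol S, via acylketene 14 (not isolated), via cyclohexadienone 15 (not isolated)
Conditions: PhMe (0.005 M, slow addition), 110 °C, N2
Reagents that add atoms: none
Why: Proposed new method: at 110 °C the dioxinone of 13 undergoes its usual retro-[4+2] loss of acetone to acylketene 14, with C5 as the ketene carbon and C7 as the acyl carbon; enolisation of C8–H towards C7 gives a dienylketene C5=C6–C7(OH)=C8–C8a=C4a that closes by thermal 6π-electrocyclisation between C5 and C4a (ring A, six-membered), and cyclohexadienone 15 tautomerises irreversibly to the phloroglucinol. The closest known reaction types are the dienylketene electrocyclisation that ends the Danheiser benzannulation and the C-acylation of enols by dioxinone-derived acylketenes; the polar alternative, attack of the vinylogous-ester carbon C4a on the ketene followed by loss of the C8 proton, leads to the same 15. No stereocentre is created (C4a–H of 15 is lost on enolisation), and C2 is untouched because no base, acid or metal is present, which also spares the allylic acetate and the silyl ethers. Regiochemistry is a consequence of connectivity, not a selectivity: O1 is already bonded to C8a and the chain already sits on C8. The selectivity needed is intramolecular C-acylation over capture of 14 by a second molecule (dimerisation, or acylation of product phenols); it is secured by high dilution and by the fact that no oxygen nucleophile in 14 can reach C5 through a ring smaller than eight.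

Step 10
Reactants: 16 3',4'-bis-O-TBS-kanzonol S
Product: 17 kanzonol S
Conditions: Et3N·3HF, THF, 0 to 23 °C
Reagents that add atoms: none
Why: Fluoride-mediated cleavage of the two aryl silyl ethers under slightly acidic, non-nucleophilic conditions; the primary acetate, the (E)-alkene and the base-labile C2 centre are not affected.

## Compound list

1 | 3,4-dihydroxybenzaldehyde | O=Cc1ccc(O)c(O)c1 | starting material
2 | 3,4-bis(tert-butyldimethylsilyloxy)benzaldehyde | O=Cc1ccc(O[Si](C)(C)C(C)(C)C)c(O[Si](C)(C)C(C)(C)C)c1 | intermediate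
3 | Danishefsky's diene, (E)-1-methoxy-3-(trimethylsilyloxy)buta-1,3-diene | CO/C=C/C(=C)O[Si](C)(C)C | starting material
4 | (5S,E)-5-Ar-1-methoxy-5-(trimethylsilyloxy)pent-1-en-3-one (Mukaiyama aldol adduct, not isolated) | CO/C=C/C(=O)C[C@H](O[Si](C)(C)C)c1ccc(O[Si](C)(C)C(C)(C)C)c(O[Si](C)(C)C(C)(C)C)c1 | intermediate
5 | (2S)-2-Ar-2,3-dihydro-4H-pyran-4-one | O=C1C[C@@H](c2ccc(O[Si](C)(C)C(C)(C)C)c(O[Si](C)(C)C(C)(C)C)c2)OC=C1 | intermediate
6 | 2,2,6-trimethyl-4H-1,3-dioxin-4-one | CC1=CC(=O)OC(C)(C)O1 | starting material
7 | 2,2-dimethyl-6-methylidene-4-(trimethylsilyloxy)-6H-1,3-dioxine | C=C1C=C(O[Si](C)(C)C)OC(C)(C)O1 | intermediate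
8 | (2S,6R)-2-Ar-6-[(2,2-dimethyl-4-oxo-4H-1,3-dioxin-6-yl)methyl]-4-(trimethylsilyloxy)-3,6-dihydro-2H-pyran (2,6-trans) | C[Si](C)(C)OC1=C[C@@H](CC2=CC(=O)OC(C)(C)O2)O[C@H](c2ccc(O[Si](C)(C)C(C)(C)C)c(O[Si](C)(C)C(C)(C)C)c2)C1 | intermediate
9 | 6-{[(2S)-2-Ar-4-oxo-3,4-dihydro-2H-pyran-6-yl]methyl}-2,2-dimethyl-4H-1,3-dioxin-4-one | O=C1C[C@@H](c2ccc(O[Si](C)(C)C(C)(C)C)c(O[Si](C)(C)C(C)(C)C)c2)OC(CC2=CC(=O)OC(C)(C)O2)=C1 | intermediate
10 | 2-methyl-2-vinyloxirane (racemic) | CC1(C=C)CO1 | starting material
11 | (E)-4-chloro-2-methylbut-2-en-1-ol | OC/C(C)=C/CCl | intermediate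
12 | (E)-4-chloro-2-methylbut-2-en-1-yl acetate | CC(=O)OC/C(C)=C/CCl | intermediate
13 | (E)-5-[(2S)-2-Ar-4-oxo-3,4-dihydro-2H-pyran-6-yl]-5-(2,2-dimethyl-4-oxo-4H-1,3-dioxin-6-yl)-2-methylpent-2-en-1-yl acetate (epimers at C8) | CC(=O)OC/C(C)=C/CC(C1=CC(=O)OC(C)(C)O1)C1=CC(=O)C[C@@H](c2ccc(O[Si](C)(C)C(C)(C)C)c(O[Si](C)(C)C(C)(C)C)c2)O1 | intermediate
14 | (E)-5-[(2S)-2-Ar-4-oxo-3,4-dihydro-2H-pyran-6-yl]-2-methyl-6,8-dioxoocta-2,7-dien-1-yl acetate (acylketene, not isolated) | CC(=O)OC/C(C)=C/CC(C(=O)C=C=O)C1=CC(=O)C[C@@H](c2ccc(O[Si](C)(C)C(C)(C)C)c(O[Si](C)(C)C(C)(C)C)c2)O1 | intermediate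
15 | (2S)-8-[(E)-4-acetoxy-3-methylbut-2-enyl]-2-Ar-7-hydroxy-2,3-dihydro-4H-chromene-4,5(4aH)-dione (cyclohexadienone, not isolated) | CC(=O)OC/C(C)=C/CC1=C2O[C@H](c3ccc(O[Si](C)(C)C(C)(C)C)c(O[Si](C)(C)C(C)(C)C)c3)CC(=O)C2C(=O)C=C1O | intermediate
16 | (2S)-8-[(E)-4-acetoxy-3-methylbut-2-enyl]-2-[3,4-bis(tert-butyldimethylsilyloxy)phenyl]-5,7-dihydroxychroman-4-one (3',4'-bis-O-TBS-kanzonol S) | CC(=O)OC/C(C)=C/Cc1c(O)cc(O)c2c1O[C@H](c1ccc(O[Si](C)(C)C(C)(C)C)c(O[Si](C)(C)C(C)(C)C)c1)CC2=O | intermediate
17 | kanzonol S, (2S)-8-[(E)-4-acetoxy-3-methylbut-2-enyl]-2-(3,4-dihydroxyphenyl)-5,7-dihydroxychroman-4-one | CC(=O)OC/C(C)=C/Cc1c(O)cc(O)c2c1O[C@H](c1ccc(O)c(O)c1)CC2=O | target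

## Step count and risks

Total: 10 steps. Longest linear sequence: 7 steps (1, 2, 4, 5, 8, 9, 10).

Step 9 (key step, proposed new method). The most likely failure is bimolecular capture of the acylketene (dimerisation, or O-acylation by phenols of product already formed) outrunning the intramolecular C-acylation, because C4a of a vinylogous ester is only a modest nucleophile and ring closure depends on enolisation at C8. Fallback, ionic instead of pericyclic: it sets out from 13, which is heated in toluene containing methanol so that the acylketene is intercepted as methyl β-keto ester F1 (standard dioxinone alcoholysis). F1 is closed by the Claisen condensation known for converting triketo esters into acylphloroglucinols, Mg(OMe)2 in MeOH at 23 °C; the extended enolate formed at C8 attacks the ester carbon C5 through C4a. The same medium transesterifies the acetate, and KHF2 in MeOH completes removal of the aryl silyl ethers, giving pentaol F2. The primary allylic alcohol of F2 is then acetylated in the presence of the four phenols with Candida antarctica lipase B and vinyl acetate, a known chemoselectivity, and the route is rejoined at 17. Because this closure is basic, the enantiomeric purity at C2 would have to be checked; that is why it is the fallback and not the plan.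

Step 8. The delocalised anion of 9 may be alkylated at oxygen or at its α-carbons (C4a, C6) instead of C8, may be alkylated twice, or the base may open ring C by elimination of O1. Fallback, convergent instead of linear: it sets out from 6, whose lithium dienolate (LiN(SiMe3)2, THF, −78 °C) is γ-alkylated with 12 (as the iodide, NaI) to dioxinone F3, so that the chain is bonded to the future C8 before the pyranone is present. F3 is converted to silyl dienol ether F4 (LiN(SiMe3)2, TMSCl). F4 is added to 5 under the conditions of step 4 to give enol ether F5, and Pd(OAc)2 as in step 5 gives 13, where the route is rejoined.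

Step 4. The silyloxy-pyrylium intermediate may ionise at the benzylic C2–O1 bond (erosion of enantiomeric purity with the electron-rich aryl group), or the dienol ether may add through its α-carbon. Fallback, acylation instead of conjugate addition and re-oxidation: it sets out from 2. Catalytic asymmetric hetero-Diels–Alder reaction with Brassard's diene (1,1-dimethoxy-3-(trimethylsilyloxy)buta-1,3-diene) gives lactone F6, in which C8a is a carbonyl carbon and C4a carries no acidic hydrogen. Addition of the dianion of tert-butyl acetoacetate (NaH, then n-BuLi) to the lactone carbonyl, followed by acid-induced loss of methanol, gives pyranone β-keto ester F7. Treatment of F7 with acetone, (CF3CO)2O and CF3CO2H closes the dioxinone and rejoins the route at 9, bypassing steps 4 and 5.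

## Further compounds

F1 | step 9 | methyl (E)-8-acetoxy-4-[(2S)-2-Ar-4-oxo-3,4-dihydro-2H-pyran-6-yl]-7-methyl-3-oxooct-6-enoate | COC(=O)CC(=O)C(C/C=C(\C)COC(C)=O)C1=CC(=O)C[C@@H](c2ccc(O[Si](C)(C)C(C)(C)C)c(O[Si](C)(C)C(C)(C)C)c2)O1
F2 | step 9 | (2S)-2-(3,4-dihydroxyphenyl)-5,7-dihydroxy-8-[(E)-4-hydroxy-3-methylbut-2-enyl]chroman-4-one | OC/C(C)=C/Cc1c(O)cc(O)c2c1O[C@H](c1ccc(O)c(O)c1)CC2=O
F3 | step 8 | (E)-5-(2,2-dimethyl-4-oxo-4H-1,3-dioxin-6-yl)-2-methylpent-2-en-1-yl acetate | CC(=O)OC/C(C)=C/CCC1=CC(=O)OC(C)(C)O1
F4 | step 8 | (E)-5-[2,2-dimethyl-4-(trimethylsilyloxy)-6H-1,3-dioxin-6-ylidene]-2-methylpent-2-en-1-yl acetate | CC(=O)OC/C(C)=C/CC=C1C=C(O[Si](C)(C)C)OC(C)(C)O1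
F5 | step 8 | (E)-5-[(2,6-trans,6S)-6-Ar-4-(trimethylsilyloxy)-3,6-dihydro-2H-pyran-2-yl]-5-(2,2-dimethyl-4-oxo-4H-1,3-dioxin-6-yl)-2-methylpent-2-en-1-yl acetate | C[Si](C)(C)OC1=C[C@@H](C(C/C=C(\C)COC(C)=O)C2=CC(=O)OC(C)(C)O2)O[C@H](c2ccc(O[Si](C)(C)C(C)(C)C)c(O[Si](C)(C)C(C)(C)C)c2)C1
F6 | step 4 | (6S)-6-Ar-4-methoxy-5,6-dihydro-2H-pyran-2-one | COC1=CC(=O)O[C@H](c2ccc(O[Si](C)(C)C(C)(C)C)c(O[Si](C)(C)C(C)(C)C)c2)C1
F7 | step 4 | tert-butyl 4-[(2S)-2-Ar-4-oxo-3,4-dihydro-2H-pyran-6-yl]-3-oxobutanoate | CC(C)(C)OC(=O)CC(=O)CC1=CC(=O)C[C@@H](c2ccc(O[Si](C)(C)C(C)(C)C)c(O[Si](C)(C)C(C)(C)C)c2)O1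
A1 | alternative 1 | 1-[2-hydroxy-4,6-bis(methoxymethoxy)-3-(3-methylbut-2-enyl)phenyl]ethanone | CC(=O)c1c(O)c(CC=C(C)C)c(OCOC)cc1OCOC
A2 | alternative 1 | (E)-3-[3,4-bis(methoxymethoxy)phenyl]-1-[2-hydroxy-4,6-bis(methoxymethoxy)-3-(3-methylbut-2-enyl)phenyl]prop-2-en-1-one | COCOc1ccc(/C=C/C(=O)c2c(O)c(CC=C(C)C)c(OCOC)cc2OCOC)cc1OCOC
A3 | alternative 1 | racemic 2-[3,4-bis(methoxymethoxy)phenyl]-5,7-bis(methoxymethoxy)-8-(3-methylbut-2-enyl)chroman-4-one | COCOc1ccc(C2CC(=O)c3c(OCOC)cc(OCOC)c(CC=C(C)C)c3O2)cc1OCOC
A4 | alternative 2 | (2S)-2-[3,4-bis(tert-butyldimethylsilyloxy)phenyl]-5,7-dihydroxychroman-4-one | O=C1C[C@@H](c2ccc(O[Si](C)(C)C(C)(C)C)c(O[Si](C)(C)C(C)(C)C)c2)Oc2cc(O)cc(O)c12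
A5 | alternative 2 | (2S)-7-[(1-acetoxy-2-methylbut-3-en-2-yl)oxy]-2-[3,4-bis(tert-butyldimethylsilyloxy)phenyl]-5-hydroxychroman-4-one | CC(=O)OCC(C)(C=C)Oc1cc(O)c2c(c1)O[C@H](c1ccc(O[Si](C)(C)C(C)(C)C)c(O[Si](C)(C)C(C)(C)C)c1)CC2=O
A6 | alternative 3 | 8-[(E)-4-(tert-butyldimethylsilyloxy)-3-methylbut-2-enyl]-5,7-bis(methoxymethoxy)-4H-chromen-4-one | CC(C)(C)[Si](C)(C)OC/C(C)=C/Cc1c(OCOC)cc(OCOC)c2c1occc2=O
A7 | alternative 3 | 3,4-bis(tert-butyldimethylsilyloxy)phenylboronic acid | OB(O)c1ccc(O[Si](C)(C)C(C)(C)C)c(O[Si](C)(C)C(C)(C)C)c1
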